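We stand before a closed, stirred vessel into which gas enters a solution that holds none at the start, while the starting material goes over to target and to other capture product. Flask maple is the asked flask, followed so far; oak is the earlier run at lower loading.

common to all: gas 16 mM (held)

|  | starting material | first nucleophile | remark | time |
|---|---|---|---|---|
| maple | 0.30 M | 1.2 M | the very flask that is asked about, followed so far |  |
| oak | 0.20 M | 1.2 M | run made earlier |  |
| flask | 0.30 M | 1.20 M |  | 20 h |

| run | time / h | target / % | other capture product / % |
|---|---|---|---|
| maple | 1.00 | 1.3 | 5.8 |
| maple | 2.00 | 1.5 | 12.5 |
| maple | 3.00 | 1.6 | 17.9 |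
| maple | 4.00 | 2.4 | 23.5 |
| maple | 5.00 | 2.5 | 28.0 |
| maple | 6.00 | 2.6 | 33.1 |
| oak | 1.00 | 0.5 | 6.2 |
| oak | 2.00 | 1.1 | 12.4 |
| oak | 3.00 | 1.4 | 19.0 |
| oak | 5.00 | 2.3 | 29.4 |
| oak | 8.00 | 2.5 | 41.9 |
| oak | 15.0 | 3.8 | 64.3 |

(scatter of a reading: 0.3 percentage points)

- share of target in target plus other capture product at 20 min
- share of target in target plus other capture product at 20 h
- which of target and other capture product there is more of at 20 h

- the numbers in the tables scatter with a standard deviation of 0.3 percentage points
- at the start none of the gas is in solution

In maple the running share of target falls from 18.3% at 1.00 h to 7.28% at 6.00 h, and we take this last reading as our bound from above for 20 h. For the bound from below we use oak: between 2.00 h and 15.0 h, target made up 4.95% of what was newly formed. We call this the portion share, the differential selectivity, and maple's own later readings give 5.07%.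

To tighten the bracket, we read a first-order constant of 0.0736 h⁻¹ from maple's two products together, which puts them at 77.1% by 20 h. Adding the new part at the portion share gives our estimate of 6.03%, with other capture product ahead. The 20 min share lies before any reading, so we bracket nothing there.

The forecast says 27%, 6.4% and other capture product, with “the dissolved gas then taking over most of the capture”. Its 6.4% stands above our estimate but inside the bracket.

The flask gives 18.2% and 6.17%, with other capture product ahead.

    starting material → intermediate (k = 0.0750 h⁻¹)
    second nucleophile + intermediate → other capture product (k = 8700 M⁻¹ h⁻¹)
    first nucleophile + intermediate → target (k = 3.70 M⁻¹ h⁻¹)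
    gas ⇌ second nucleophile, rate k4*(csat - [second nucleophile]) (kL = 1.90 h⁻¹)

The early share is below the forecast's, and the late one falls inside the bracket. At 20.0 h the second nucleophile stands at 0.0133 M. The 22% of starting material left, taken at the portion share, brings target from 4.79% to 5.88%, against 5.54% stored at 200 h. In the neighbour flask, the same flask with 1.2 M of starting material, the portion share gives 3.84% of target at 20.0 h, but that flask holds 32.2%.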